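Ring numbering: O1, C2 (C=O), C3 (bears =CH2), C4 (bears CO2H, S), C5 (bears the 13-acetoxytridecyl chain, R). C4 and C5 are trans.
Cuts, in order: acetyl–O, C3=CH2, C4–CO2H traced back to C4–phenyl, O1 taken out of C2–O1–C5, then C2–C3 and C4–C5.
Enabling feature: without O1, ring carbons C3–C2–C5–C4 form a trans-2-alkyl-3-phenylcyclobutanone. C5 is alpha to the C=O and so epimerisable, and C2, C5 and the whole oxygenated chain are the skeleton of one C15 fatty amide.
Forward: the C15 amide is made first, and keteniminium plus styrene closes the four-membered ring. Baeyer–Villiger oxygen insertion widens it to the five-membered lactone, followed by phenyl to CO2H, C3 methylenation and O-acetylation.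
Stereochemistry: C4 comes from the C2-symmetric trans-2,5-dimethylpyrrolidine on the keteniminium nitrogen, C5 from equilibration to the trans ketone, and the oxygen insertion retains both.

Key step: step 3

The enantiomer of the auxiliary is chosen to deliver the (3S) benzylic centre of the cyclobutanone.

Step 1
Reactants: 1 15-hydroxypentadecanoic acid
Product: 2 15-acetoxypentadecanoic acid
Conditions: Ac2O (2.5 equiv), pyridine, 4-dimethylaminopyridine (cat.), 0 °C to rt; H2O quench; 1 M HCl wash
Reagents that add atoms: acetic anhydride, CC(=O)OC(C)=O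
Why: Routine O-acetylation of a primary alcohol under nucleophilic catalysis; any mixed anhydride formed at the carboxyl end is hydrolysed in the aqueous quench, and no stereocentre is involved.

Step 2
Reactants: 2 15-acetoxypentadecanoic acid; 3 trans-2,5-dimethylpyrrolidine (the antipode that leads to 10)
Product: 5 15-(trans-2,5-dimethylpyrrolidin-1-yl)-15-oxopentadecyl acetate, via 15-acetoxypentadecanoyl chloride 4 (not isolated)
Conditions: (COCl)2, N,N-dimethylformamide (cat.), CH2Cl2, 0 °C to rt, evaporate; 3, Et3N, CH2Cl2, 0 °C to rt
Reagents that add atoms: oxalyl chloride, O=C(Cl)C(=O)Cl (chlorine of 4 only; no atom of it stays in 5)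
Why: Acid chloride formation under Vilsmeier catalysis followed by N-acylation is the dependable way to acylate this doubly alpha-branched secondary amine, and it touches neither the amine's two stereocentres nor the acetate.

Step 3
Reactants: 5 15-(trans-2,5-dimethylpyrrolidin-1-yl)-15-oxopentadecyl acetate; 6 styrene
Product: 10 (2R,3S)-2-(13-acetoxytridecyl)-3-phenylcyclobutan-1-one, via triflyloxyiminium triflate 7 (not isolated), via keteniminium triflate 8 (not isolated), via cyclobutaniminium triflate 9 (not isolated)
Conditions: Tf2O (1.1 equiv), CH2Cl2, −25 °C; 6 (4 equiv) + 2,4,6-collidine (1.3 equiv), −25 to 40 °C; H2O, 40 °C; 1,8-diazabicyclo[5.4.0]undec-7-ene (cat.), CH2Cl2, rt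
Reagents that add atoms: water, O (ketone oxygen of 10); triflic anhydride, O=S(=O)(OS(=O)(=O)C(F)(F)F)C(F)(F)F (triflyl group and counter-ions of 7 to 9 only)
Why: Tf2O sulfonylates the amide oxygen to give 7, and collidine removes an alpha-proton as triflate leaves to give the linear keteniminium 8; its sp carbon (future C2) is attacked by the terminal CH2 of styrene (future C3), and the benzylic cation so formed (future C4) is captured by the enamine carbon (future C5). This is the keteniminium–alkene (2+2) cycloaddition, known for styrene with achiral amides and for 2,5-dimethylpyrrolidine amides with other alkenes. The four-membered ring closes in a stepwise polar manner, C2–C3 first and C4–C5 second (cation–enamine collapse to iminium 9), after which water converts C=N+ into C=O and returns the auxiliary. C4 is fixed by the auxiliary: its C2 axis allows only one keteniminium, styrene approaches on the side away from the alkyl chain, and the pyrrolidine methyl group on that side pushes the phenyl-bearing carbon to the open flank. C5 is under thermodynamic control, because it is alpha to the iminium and then to the ketone and drains to the trans isomer, a process completed by the catalytic base. The step needs regioselectivity (the benzylic cation places phenyl beta to C=O), chemoselectivity (the amide oxygen is far more nucleophilic towards Tf2O than the acetate) and suppression of styrene oligomerisation (7 is preformed so that styrene never meets free Tf2O, and collidine stays in slight excess over acid).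

Step 4
Reactants: 10 (2R,3S)-2-(13-acetoxytridecyl)-3-phenylcyclobutan-1-one
Product: 11 (4R,5R)-5-(13-acetoxytridecyl)-4-phenyloxolan-2-one (trans; the C4 descriptor changes through ligand ranking only)
Conditions: mCPBA (1.3 equiv), CH2Cl2, 0 °C to rt
Reagents that add atoms: 3-chloroperoxybenzoic acid, O=C(OO)c1cccc(Cl)c1
Why: In this strain-accelerated Baeyer–Villiger oxidation the more substituted alpha-carbon C5 migrates in preference to the C3 methylene and with retention, so O1 enters between C2 and C5 with the trans relation intact, while phenyl and acetate are inert to the peracid.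

Step 5
Reactants: 11 (4R,5R)-5-(13-acetoxytridecyl)-4-phenyloxolan-2-one
Product: 12 (2R,3S)-2-(13-acetoxytridecyl)-5-oxooxolane-3-carboxylic acid
Conditions: RuCl3·xH2O (5 mol %), NaIO4 (16 equiv), EtOAc/MeCN/H2O (2:2:3), rt
Reagents that add atoms: sodium periodate, [Na+].[O-]I(=O)(=O)=O (oxygen relayed through RuO4); water, O
Why: Catalytic RuO4 degradation of a phenyl ring to a carboxylic acid is precedented on beta-aryl butyrolactones; the ipso carbon stays as the carboxyl carbon so no bond at C4 is broken, and acetate, lactone and saturated chain oxidise far more slowly than the arene.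

Step 6
Reactants: 12 (2R,3S)-2-(13-acetoxytridecyl)-5-oxooxolane-3-carboxylic acid
Product: 14 (2R,3S)-2-(13-hydroxytridecyl)-4-methylidene-5-oxooxolane-3-carboxylic acid, via carboxylated lactone diacid 13 (not isolated)
Conditions: MeOMgOCO2Me (2 M in DMF, ca. 35 equiv), 135 °C, N2; cold 6 M HCl, EtOAc extraction; crude 13, 37% aq. HCHO, PhNHMe, NaOAc, AcOH, rt
Reagents that add atoms: formaldehyde, C=O (the exocyclic CH2); methoxymagnesium methyl carbonate, COC(=O)O[Mg]OC (new carboxyl carbon of 13 only)
Why: Carboxylation of the lactone alpha-CH2 with the Stiles reagent (driven by the magnesium chelate) followed by decarboxylative Mannich methylenation is the standard end game for paraconic acids; the long heating with excess methoxide-bearing reagent should strip the acetate as volatile methyl acetate, a loss that is accepted and repaired in step 7 (any molecule keeping its acetate is already 15), and C4 stays trans to the now fixed C5.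

Step 7
Reactants: 14 (2R,3S)-2-(13-hydroxytridecyl)-4-methylidene-5-oxooxolane-3-carboxylic acid
Product: 15 (2R,3S)-2-(13-acetoxytridecyl)-4-methylidene-5-oxooxolane-3-carboxylic acid (target)
Conditions: vinyl acetate (5 equiv), immobilised Candida antarctica lipase B, t-BuOMe, 30 °C
Reagents that add atoms: vinyl acetate, C=COC(C)=O
Why: Irreversible lipase-catalysed transesterification with an enol ester acetylates the unhindered fatty-type primary alcohol at neutral pH and leaves the hindered ring carboxyl alone, which avoids the amine bases and hot anhydride that would move the exocyclic double bond into the ring and erase C4.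

Compound list
1 | 15-hydroxypentadecanoic acid | OCCCCCCCCCCCCCCC(=O)O | starting material
2 | 15-acetoxypentadecanoic acid | CC(=O)OCCCCCCCCCCCCCCC(=O)O | intermediate
3 | trans-2,5-dimethylpyrrolidine (one antipode; free or bound, it is drawn without stereodescriptors throughout) | CC1CCC(C)N1 | starting material
4 | 15-acetoxypentadecanoyl chloride | CC(=O)OCCCCCCCCCCCCCCC(=O)Cl | intermediate (not isolated)
5 | 15-(trans-2,5-dimethylpyrrolidin-1-yl)-15-oxopentadecyl acetate | CC(=O)OCCCCCCCCCCCCCCC(=O)N1C(C)CCC1C | intermediate
6 | styrene | C=Cc1ccccc1 | starting material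
7 | 1-[15-acetoxy-1-(triflyloxy)pentadecylidene]-trans-2,5-dimethylpyrrolidinium triflate | CC(=O)OCCCCCCCCCCCCCCC(OS(=O)(=O)C(F)(F)F)=[N+]1C(C)CCC1C.[O-]S(=O)(=O)C(F)(F)F | intermediate (not isolated)
8 | 1-(15-acetoxypentadec-1-enylidene)-trans-2,5-dimethylpyrrolidinium triflate (keteniminium salt) | CC(=O)OCCCCCCCCCCCCCC=C=[N+]1C(C)CCC1C.[O-]S(=O)(=O)C(F)(F)F | intermediate (not isolated)
9 | 1-[(2R,3S)-2-(13-acetoxytridecyl)-3-phenylcyclobutylidene]-trans-2,5-dimethylpyrrolidinium triflate (drawn as the trans isomer, to which the C2 epimer drains) | C1C(=[N+]2C(C)CCC2C)[C@H](CCCCCCCCCCCCCOC(C)=O)[C@H]1c3ccccc3.[O-]S(=O)(=O)C(F)(F)F | intermediate (not isolated)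
10 | (2R,3S)-2-(13-acetoxytridecyl)-3-phenylcyclobutan-1-one (trans) | C1C(=O)[C@H](CCCCCCCCCCCCCOC(C)=O)[C@H]1c2ccccc2 | intermediate
11 | (4R,5R)-5-(13-acetoxytridecyl)-4-phenyloxolan-2-one (trans) | C1C(=O)O[C@H](CCCCCCCCCCCCCOC(C)=O)[C@H]1c2ccccc2 | intermediate
12 | (2R,3S)-2-(13-acetoxytridecyl)-5-oxooxolane-3-carboxylic acid (trans) | C1C(=O)O[C@H](CCCCCCCCCCCCCOC(C)=O)[C@H]1C(=O)O | intermediate
13 | (2R,3S)-2-(13-hydroxytridecyl)-5-oxooxolane-3,4-dicarboxylic acid (C4 labile, left open) | OC(=O)C1C(=O)O[C@H](CCCCCCCCCCCCCO)[C@H]1C(=O)O | intermediate (not isolated)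
14 | (2R,3S)-2-(13-hydroxytridecyl)-4-methylidene-5-oxooxolane-3-carboxylic acid | C=C1C(=O)O[C@H](CCCCCCCCCCCCCO)[C@H]1C(=O)O | intermediate
15 | (2R,3S)-2-(13-acetoxytridecyl)-4-methylidene-5-oxooxolane-3-carboxylic acid | C=C1C(=O)O[C@H](CCCCCCCCCCCCCOC(C)=O)[C@H]1C(=O)O | target

Total step count: 7. Longest linear sequence: 7 (1 to 15).

Steps most likely to fail

**Risk at step 3.** Facial discrimination may be weak when the benzylic carbon closes onto the enamine carbon, because the auxiliary sits on the far side of the forming ring. In that case 10 would form in low enantiomeric purity. Oligomerisation of styrene would cost throughput but not purity.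
- The fallback takes enantiopurity from a classical resolution instead of from the auxiliary.
- It sets out from 10 of whatever enantiomeric purity, which is carried through steps 4 and 5 unchanged.
- Acid 12 is then combined with enantiopure 1-phenylethylamine in EtOAc/hexane, and the less soluble salt, 1-phenylethylammonium (2R,3S)-2-(13-acetoxytridecyl)-5-oxooxolane-3-carboxylate F1, is recrystallised to constant rotation.
- The amine is used in whichever antipode pairs with the wanted acid in the less soluble salt.
- Partition between dilute HCl and EtOAc returns 12, where the route is rejoined.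

**Risk at step 5.** Degradation of the unactivated phenyl ring may be slow. The long exposure to a large excess of oxidant would then allow creeping oxidation of chain C–H bonds and loss of mass balance.
- The fallback changes the masked carboxyl from an arene to a vinyl group, so that a mild alkene cleavage replaces exhaustive ring degradation.
- It sets out from amide 5 (enantiomer chosen for the configuration of F3), activated as in step 3 (through 7 and 8) but with buta-1,3-diene as the alkene.
- By way of the allyl cation this should give 1-[(2R,3R)-2-(13-acetoxytridecyl)-3-ethenylcyclobutylidene]-trans-2,5-dimethylpyrrolidinium triflate F2.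
- Hydrolysis and equilibration then give (2R,3R)-2-(13-acetoxytridecyl)-3-ethenylcyclobutan-1-one F3. It has the same spatial arrangement as 10, and the C3 descriptor changes only because vinyl ranks below C2.
- One equivalent of mCPBA at 0 °C (the strained ketone reacts faster than a monosubstituted alkene) gives (4R,5R)-5-(13-acetoxytridecyl)-4-ethenyloxolan-2-one F4.
- Ozonolysis with Me2S work-up gives (2R,3S)-2-(13-acetoxytridecyl)-5-oxooxolane-3-carbaldehyde F5.
- Pinnick oxidation (NaClO2, NaH2PO4, 2-methylbut-2-ene, t-BuOH/H2O) rejoins the route at 12.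

**Risk at step 6.** Carboxylation may be incomplete, material may be lost thermally during the long heating, or the new double bond may drift into the ring.
- The fallback uses enolate aminomethylation and Hofmann-type elimination in place of carboxylation. Strong base cannot coexist with the acetate, so the acetate is removed first.
- It sets out from 12. LiOH in aqueous THF followed by 2 M HCl, which recloses the lactone, gives (2R,3S)-2-(13-hydroxytridecyl)-5-oxooxolane-3-carboxylic acid F6.
- LiN(SiMe3)2 (3.3 equiv, THF, −78 °C) and dimethylmethylideneammonium iodide (Eschenmoser's salt) give (2R,3S)-4-[(dimethylamino)methyl]-2-(13-hydroxytridecyl)-5-oxooxolane-3-carboxylic acid F7.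
- MeI in MeOH gives {[(4S,5R)-4-carboxy-5-(13-hydroxytridecyl)-2-oxooxolan-3-yl]methyl}trimethylammonium iodide F8.
- Brief shaking with aq. NaHCO3/EtOAc brings about the elimination and rejoins the route at 14.

Further compounds
F1 | step 3 | 1-phenylethylammonium (2R,3S)-2-(13-acetoxytridecyl)-5-oxooxolane-3-carboxylate (one antipode of the amine, drawn without its stereodescriptor) | C1C(=O)O[C@H](CCCCCCCCCCCCCOC(C)=O)[C@H]1C(=O)[O-].CC([NH3+])c2ccccc2
F2 | step 5 | 1-[(2R,3R)-2-(13-acetoxytridecyl)-3-ethenylcyclobutylidene]-trans-2,5-dimethylpyrrolidinium triflate | C1C(=[N+]2C(C)CCC2C)[C@H](CCCCCCCCCCCCCOC(C)=O)[C@H]1C=C.[O-]S(=O)(=O)C(F)(F)F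
F3 | step 5 | (2R,3R)-2-(13-acetoxytridecyl)-3-ethenylcyclobutan-1-one | C1C(=O)[C@H](CCCCCCCCCCCCCOC(C)=O)[C@H]1C=C
F4 | step 5 | (4R,5R)-5-(13-acetoxytridecyl)-4-ethenyloxolan-2-one | C1C(=O)O[C@H](CCCCCCCCCCCCCOC(C)=O)[C@H]1C=C
F5 | step 5 | (2R,3S)-2-(13-acetoxytridecyl)-5-oxooxolane-3-carbaldehyde | C1C(=O)O[C@H](CCCCCCCCCCCCCOC(C)=O)[C@H]1C=O
F6 | step 6 | (2R,3S)-2-(13-hydroxytridecyl)-5-oxooxolane-3-carboxylic acid | C1C(=O)O[C@H](CCCCCCCCCCCCCO)[C@H]1C(=O)O
F7 | step 6 | (2R,3S)-4-[(dimethylamino)methyl]-2-(13-hydroxytridecyl)-5-oxooxolane-3-carboxylic acid (C4 left open) | CN(C)CC1C(=O)O[C@H](CCCCCCCCCCCCCO)[C@H]1C(=O)O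
F8 | step 6 | {[(4S,5R)-4-carboxy-5-(13-hydroxytridecyl)-2-oxooxolan-3-yl]methyl}trimethylammonium iodide | C[N+](C)(C)CC1C(=O)O[C@H](CCCCCCCCCCCCCO)[C@H]1C(=O)O.[I-]
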